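**Retrosynthetic overview**

1. The target is guibourtinidol-(4α→6)-fisetinidol. The last step removes five benzyl ethers; before it, one double hydroboration–oxidation of a bis(4H-chromene) sets C2 and C3 of both units (upper ring anti to the C4 aryl group, lower ring by a chiral borane).
2. Key disconnection: both pyran rings are opened at O1–C8a (aryl C–O), and the lower one also at C3–C4. This gives an open-chain β,β-diaryl ketone carrying one benzylic bromide and two aryl bromides, plus 3,4-bis(benzyloxy)acetophenone.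
3. Enabling feature: in each flavan unit O1 sits on C8a, the ring-A carbon next to C4a (which carries C4), and C2 carries O1 and ring B. So O1–C2–C3 is the O–C=C of an aryl ketone enolate and C4–C4a–C8a is a 2-bromobenzyl unit; the lower C4 is a CH2 para to the C7 oxygen, i.e. a very reactive 4-alkoxybenzyl bromide.
4. The C4–C6 bond between the units and the C4 stereocentre come earlier, from a rhodium-catalysed asymmetric 1,4-addition of a ring-A boronate (lower unit) to a chalcone (upper unit). The C6 position is fixed by iodination of 2-bromo-4-hydroxybenzaldehyde.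
5. Ring order: rings A and B of both units are bought as arenes; the two rings C (lower and upper pyran) are closed together in the key step.

Key step: step 9

Assumption: the sense of induction in the two reagent-controlled steps is taken from the accepted models (rhodium–chiral diene additions to E-enones in step 7; IpcBH2 from (+)-α-pinene on 1-arylcycloalkenes in step 10); if a test reaction shows the opposite sense, the antipodal ligand or borane is used and the route is otherwise unchanged.

**Route**

Step 1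
Reactants: 1 2-bromo-4-hydroxybenzaldehyde
Product: 2 2-bromo-4-hydroxy-5-iodobenzaldehyde
Conditions: NIS (1.05 equiv), TFA (cat.), MeCN, 0 °C to rt
Reagents that add atoms: N-iodosuccinimide, O=C1CCC(=O)N1I
Why: Electrophilic aromatic iodination; the hydroxyl group directs ortho, and of the two ortho carbons C5 is the unhindered one (also para to Br and meta to CHO), so iodine should enter at the carbon that becomes C6 of ring A of the lower unit.

Step 2
Reactants: 2 2-bromo-4-hydroxy-5-iodobenzaldehyde
Product: 3 4-(benzyloxy)-2-bromo-5-iodobenzaldehyde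
Conditions: BnBr, K2CO3, DMF, rt
Reagents that add atoms: benzyl bromide, BrCc1ccccc1
Why: Williamson ether synthesis on the phenoxide; no other nucleophilic site is present.

Step 3
Reactants: 3 4-(benzyloxy)-2-bromo-5-iodobenzaldehyde
Product: 4 [4-(benzyloxy)-2-bromo-5-iodophenyl]methanol
Conditions: NaBH4, THF/MeOH, 0 °C
Reagents that add atoms: none
Why: Chemoselective hydride reduction of the aldehyde; aryl halides and the benzyl ether are inert to NaBH4.

Step 4
Reactants: 4 [4-(benzyloxy)-2-bromo-5-iodophenyl]methanol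
Product: 5 [4-(benzyloxy)-2-bromo-5-(4,4,5,5-tetramethyl-1,3,2-dioxaborolan-2-yl)phenyl]methanol
Conditions: B2pin2, PdCl2(dppf) (3 mol %), KOAc, DMSO, 60 °C
Reagents that add atoms: bis(pinacolato)diboron, CC1(C)OB(OC1(C)C)B1OC(C)(C)C(C)(C)O1
Why: Miyaura borylation; zerovalent palladium inserts into the C–I bond much faster than into the C–Br bond and KOAc is too weak a base to start Suzuki coupling of the product, so the bromine needed later should survive.

Step 5
Reactants: 1 2-bromo-4-hydroxybenzaldehyde
Product: 6 4-(benzyloxy)-2-bromobenzaldehyde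
Conditions: BnBr, K2CO3, DMF, rt
Reagents that add atoms: benzyl bromide, BrCc1ccccc1
Why: Williamson ether synthesis on the phenoxide.

Step 6
Reactants: 6 4-(benzyloxy)-2-bromobenzaldehyde; 7 1-[4-(benzyloxy)phenyl]ethan-1-one
Product: 8 (2E)-3-[4-(benzyloxy)-2-bromophenyl]-1-[4-(benzyloxy)phenyl]prop-2-en-1-one
Conditions: KOH (aq), EtOH, rt
Reagents that add atoms: none
Why: Claisen–Schmidt condensation; the aldehyde has no α-hydrogen and the E-enone forms under thermodynamic control.

Step 7
Reactants: 8 (2E)-3-[4-(benzyloxy)-2-bromophenyl]-1-[4-(benzyloxy)phenyl]prop-2-en-1-one; 5 [4-(benzyloxy)-2-bromo-5-(4,4,5,5-tetramethyl-1,3,2-dioxaborolan-2-yl)phenyl]methanol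
Product: 9 (3R)-3-[4-(benzyloxy)-2-bromophenyl]-3-[2-(benzyloxy)-4-bromo-5-(hydroxymethyl)phenyl]-1-[4-(benzyloxy)phenyl]propan-1-one
Conditions: [RhCl(C2H4)2]2 (2.5 mol %), (S,S)-Ph-bod (2,5-diphenylbicyclo[2.2.2]octa-2,5-diene, 5.5 mol %), KOH (0.5 equiv), dioxane/H2O (10:1), 40 °C
Reagents that add atoms: none
Why: Hayashi–Miyaura reaction (rhodium-catalysed asymmetric 1,4-addition); the aryl–rhodium species formed by transmetalation from 5 inserts the enone and the chiral diene selects the enantioface, which sets the diarylmethine stereocentre (the later C4 of the upper unit) together with the C4–C6 bond between the units, while aryl bromides and the free benzylic alcohol are tolerated by monovalent rhodium under these mild conditions.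

Step 8
Reactants: 9 (3R)-3-[4-(benzyloxy)-2-bromophenyl]-3-[2-(benzyloxy)-4-bromo-5-(hydroxymethyl)phenyl]-1-[4-(benzyloxy)phenyl]propan-1-one
Product: 10 (3R)-3-[4-(benzyloxy)-2-bromophenyl]-3-[2-(benzyloxy)-4-bromo-5-(bromomethyl)phenyl]-1-[4-(benzyloxy)phenyl]propan-1-one
Conditions: CBr4, PPh3, CH2Cl2, 0 °C; filtered through a short pad and used at once
Reagents that add atoms: carbon tetrabromide, BrC(Br)(Br)Br
Why: Appel reaction; the neutral conditions leave the ketone and the stereocentre untouched, and the only hydroxyl group is the benzylic one.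

Step 9
Reactants: 10 (3R)-3-[4-(benzyloxy)-2-bromophenyl]-3-[2-(benzyloxy)-4-bromo-5-(bromomethyl)phenyl]-1-[4-(benzyloxy)phenyl]propan-1-one; 11 1-[3,4-bis(benzyloxy)phenyl]ethan-1-one
Product: 14 (4S)-7-(benzyloxy)-4-{7-(benzyloxy)-2-[3,4-bis(benzyloxy)phenyl]-4H-chromen-6-yl}-2-[4-(benzyloxy)phenyl]-4H-chromene, via lithium enolate 12 (not isolated), via diketone dibromide 13 (not isolated)
Conditions: 11 (1.3 equiv), LiN(SiMe3)2 (1.3 equiv), THF, −78 °C; then 10, −78 to −30 °C; then CuI (20 mol %), 1,10-phenanthroline (40 mol %), Cs2CO3 (4 equiv), DMF (THF distilled off), 100 °C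
Reagents that add atoms: none
Why: The lithium enolate 12 alkylates the benzylic bromide of 10 (SN2 at a 4-alkoxybenzyl carbon, making C3–C4 of the lower unit) to give 13; Cs2CO3 then forms the Z-enolates of both aryl ketones, and monovalent copper inserts into each ortho C–Br bond and releases the enol ether by C–O reductive elimination (Ullmann-type enolate O-arylation, making O1–C8a in both units). The closest known reactions are the copper-catalysed domino C-benzylation/O-arylation of 1,3-dicarbonyl compounds with 2-bromobenzyl bromides to 4H-chromenes and the copper-catalysed O-arylation of ketone enolates to benzofurans. Each pyran ring closes as a six-membered ring by attack of the enolate oxygen on the copper-bound C8a (formally a 6-exo closure at the aryl carbon, delivered through a seven-membered aryl–copper–enolate chelate); C-arylation would need a four-membered ring and is excluded. No stereocentre is formed, the diarylmethine centre of 10 should be carried through unchanged, and the two new double bonds are fixed as C2=C3 by the position of the ketones. The step needs C-monoalkylation of 12 without proton transfer to the ketone of 10, which low temperature, the lithium counter-ion, a small excess of 12 and the high SN2 reactivity of the para-oxygenated benzylic bromide should secure; it also needs intramolecular over intermolecular O-arylation, which the ortho placement of Br next to the three-carbon tether in both units should secure.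

Step 10
Reactants: 14 (4S)-7-(benzyloxy)-4-{7-(benzyloxy)-2-[3,4-bis(benzyloxy)phenyl]-4H-chromen-6-yl}-2-[4-(benzyloxy)phenyl]-4H-chromene
Product: 16 (2R,3S,4S)-7-(benzyloxy)-4-{(2R,3S)-7-(benzyloxy)-2-[3,4-bis(benzyloxy)phenyl]-3-hydroxy-3,4-dihydro-2H-chromen-6-yl}-2-[4-(benzyloxy)phenyl]-3,4-dihydro-2H-chromen-3-ol, via bis(organoborane) 15 (not isolated)
Conditions: IpcBH2 [from (+)-α-pinene, 4 equiv], THF, −25 to 0 °C; then NaOH (aq), H2O2, 0 °C to rt
Reagents that add atoms: hydrogen peroxide, OO
Why: Asymmetric hydroboration–oxidation: B–H adds syn to each enol-ether double bond with boron on C3 (β to the ring oxygen and to the C2 aryl group); in the upper ring the borane approaches anti to the C4 aryl group (substrate control, matched with the reagent), in the lower ring the face is chosen by IpcBH2 as for 1-arylcycloalkenes, and oxidation with retention should give the 2,3-trans (upper also 3,4-trans) alcohols, four new stereocentres in all.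

Step 11
Reactants: 16 (2R,3S,4S)-7-(benzyloxy)-4-{(2R,3S)-7-(benzyloxy)-2-[3,4-bis(benzyloxy)phenyl]-3-hydroxy-3,4-dihydro-2H-chromen-6-yl}-2-[4-(benzyloxy)phenyl]-3,4-dihydro-2H-chromen-3-ol
Product: 17 (2R,3S,4R)-4-[(2R,3S)-2-(3,4-dihydroxyphenyl)-3,7-dihydroxy-3,4-dihydro-2H-chromen-6-yl]-2-(4-hydroxyphenyl)-3,4-dihydro-2H-chromene-3,7-diol (target)
Conditions: H2 (1 atm), Pd(OH)2/C, THF/MeOH, rt
Reagents that add atoms: none
Why: Catalytic hydrogenolysis of the five benzyl ethers; the ring C–O bonds and the C4–C6 bond of flavan-3-ols should survive Pd(OH)2/C at 1 atm and no stereocentre is touched (the descriptor at C4 changes from S to R only because the priorities change).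

**Compound list**

1 | 2-bromo-4-hydroxybenzaldehyde | O=Cc1ccc(O)cc1Br | starting material
2 | 2-bromo-4-hydroxy-5-iodobenzaldehyde | O=Cc1cc(I)c(O)cc1Br | intermediate
3 | 4-(benzyloxy)-2-bromo-5-iodobenzaldehyde | O=Cc1cc(I)c(OCc2ccccc2)cc1Br | intermediate
4 | [4-(benzyloxy)-2-bromo-5-iodophenyl]methanol | OCc1cc(I)c(OCc2ccccc2)cc1Br | intermediate
5 | [4-(benzyloxy)-2-bromo-5-(4,4,5,5-tetramethyl-1,3,2-dioxaborolan-2-yl)phenyl]methanol | OCc1cc(B2OC(C)(C)C(C)(C)O2)c(OCc2ccccc2)cc1Br | intermediate
6 | 4-(benzyloxy)-2-bromobenzaldehyde | O=Cc1ccc(OCc2ccccc2)cc1Br | intermediate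
7 | 1-[4-(benzyloxy)phenyl]ethan-1-one | CC(=O)c1ccc(OCc2ccccc2)cc1 | starting material
8 | (2E)-3-[4-(benzyloxy)-2-bromophenyl]-1-[4-(benzyloxy)phenyl]prop-2-en-1-one | O=C(/C=C/c1ccc(OCc2ccccc2)cc1Br)c1ccc(OCc2ccccc2)cc1 | intermediate
9 | (3R)-3-[4-(benzyloxy)-2-bromophenyl]-3-[2-(benzyloxy)-4-bromo-5-(hydroxymethyl)phenyl]-1-[4-(benzyloxy)phenyl]propan-1-one | O=C(C[C@@H](c1ccc(OCc2ccccc2)cc1Br)c1cc(CO)c(Br)cc1OCc1ccccc1)c1ccc(OCc2ccccc2)cc1 | intermediate
10 | (3R)-3-[4-(benzyloxy)-2-bromophenyl]-3-[2-(benzyloxy)-4-bromo-5-(bromomethyl)phenyl]-1-[4-(benzyloxy)phenyl]propan-1-one | O=C(C[C@@H](c1ccc(OCc2ccccc2)cc1Br)c1cc(CBr)c(Br)cc1OCc1ccccc1)c1ccc(OCc2ccccc2)cc1 | intermediate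
11 | 1-[3,4-bis(benzyloxy)phenyl]ethan-1-one | CC(=O)c1ccc(OCc2ccccc2)c(OCc2ccccc2)c1 | starting material
12 | lithium 1-[3,4-bis(benzyloxy)phenyl]ethen-1-olate | [Li]OC(=C)c1ccc(OCc2ccccc2)c(OCc2ccccc2)c1 | intermediate (not isolated)
13 | (3R)-3-[4-(benzyloxy)-2-bromophenyl]-3-{2-(benzyloxy)-5-[3-(3,4-bis(benzyloxy)phenyl)-3-oxopropyl]-4-bromophenyl}-1-[4-(benzyloxy)phenyl]propan-1-one | O=C(C[C@@H](c1ccc(OCc2ccccc2)cc1Br)c1cc(CCC(=O)c2ccc(OCc3ccccc3)c(OCc3ccccc3)c2)c(Br)cc1OCc1ccccc1)c1ccc(OCc2ccccc2)cc1 | intermediate (not isolated)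
14 | (4S)-7-(benzyloxy)-4-{7-(benzyloxy)-2-[3,4-bis(benzyloxy)phenyl]-4H-chromen-6-yl}-2-[4-(benzyloxy)phenyl]-4H-chromene | O(Cc1ccccc1)c1ccc(cc1)C1=C[C@H](c4cc5CC=C(Oc5cc4OCc4ccccc4)c4ccc(OCc5ccccc5)c(OCc5ccccc5)c4)c2ccc(OCc3ccccc3)cc2O1 | intermediate
15 | bis(organoborane): 16 with an isopinocampheyl-BH group in place of each 3-hydroxyl, same configuration | O(Cc5ccccc5)c1ccc([C@H]2Oc3cc(OCc5ccccc5)ccc3[C@@H](c3cc4c(cc3OCc5ccccc5)O[C@H](c3ccc(OCc5ccccc5)c(OCc5ccccc5)c3)[C@@H](B[C@@H]6C[C@@H]7C[C@H]([C@H]6C)C7(C)C)C4)[C@@H]2B[C@@H]6C[C@@H]7C[C@H]([C@H]6C)C7(C)C)cc1 | intermediate (not isolated)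
16 | (2R,3S,4S)-7-(benzyloxy)-4-{(2R,3S)-7-(benzyloxy)-2-[3,4-bis(benzyloxy)phenyl]-3-hydroxy-3,4-dihydro-2H-chromen-6-yl}-2-[4-(benzyloxy)phenyl]-3,4-dihydro-2H-chromen-3-ol | O(Cc5ccccc5)c1ccc([C@H]2Oc3cc(OCc5ccccc5)ccc3[C@@H](c3cc4c(cc3OCc5ccccc5)O[C@H](c3ccc(OCc5ccccc5)c(OCc5ccccc5)c3)[C@@H](O)C4)[C@@H]2O)cc1 | intermediate
17 | (2R,3S,4R)-4-[(2R,3S)-2-(3,4-dihydroxyphenyl)-3,7-dihydroxy-3,4-dihydro-2H-chromen-6-yl]-2-(4-hydroxyphenyl)-3,4-dihydro-2H-chromene-3,7-diol | Oc1ccc([C@H]2Oc3cc(O)ccc3[C@@H](c3cc4c(cc3O)O[C@H](c3ccc(O)c(O)c3)[C@@H](O)C4)[C@@H]2O)cc1 | target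

**Step count and risks**

Total step count: 11. Longest linear sequence: 9 steps (steps 1, 2, 3, 4, 7, 8, 9, 10, 11).

Steps most likely to fail:

Step 9. Proton transfer between enolate 12 and the ketone already present in 10 may lead to self-alkylation or over-alkylation. The copper-mediated enolate O-arylation may then stall or end in hydrodebromination, or the hot basic medium may move the C2=C3 double bonds. Fallback, from 13 back to 14: the sequence is stopped after the alkylation stage and 13 is isolated by aqueous work-up. Both aryl bromides are exchanged for hydroxyl by palladium-catalysed hydroxylation (Pd2(dba)3, tBuXPhos, KOH, dioxane/H2O, 80 °C) to give the bis-phenol diketone F1. Acid-catalysed cyclodehydration (PPTS, toluene, reflux, 4 Å molecular sieves) then closes both rings through the cyclic hemiketals, now by forming O1–C2, and should give 14.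

Step 10. The chiral borane may discriminate poorly between the faces of the lower enol ether, which has no stereocentre nearby; it may be mismatched with the C4-directed approach in the upper ring; or the β-aryloxy organoborane may open the ring by β-elimination. Fallback, from 14 back to 16: 14 is hydroborated with BH3·SMe2 (THF, 0 °C; then NaOH, H2O2) under substrate control only. The upper ring is set by the C4 aryl group, and the lower ring forms as both 2,3-trans isomers, 16 and its lower-unit (2S,3R) diastereomer F2. These are diastereomers because the upper unit is fixed, so they are separated by chromatography.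

Step 7. Protodeboronation of the electron-rich ortho-alkoxy aryl boronate may outrun insertion into the hindered ortho-bromo enone, or enantioface discrimination may be low. Fallback, from 4 (with 8) back to 9: 4 is silylated (TBSCl, imidazole, DMF) to the silyl ether F3. Iodine–magnesium exchange (iPrMgCl·LiCl, THF, −30 °C, C–Br left intact) gives the arylmagnesium chloride F4. Its CuI-catalysed 1,4-addition to chalcone 8 (THF, −30 °C) gives the racemic silyl-protected ketone F5, and TBAF (THF) gives the racemic alcohol F6. Preparative chromatography on a chiral stationary phase then separates 9 from its enantiomer F7.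

Further compounds
F1 | step 9 | bis-phenol diketone: 13 with OH in place of both aryl bromines, same configuration | O=C(C[C@@H](c1ccc(OCc2ccccc2)cc1O)c1cc(CCC(=O)c2ccc(OCc3ccccc3)c(OCc3ccccc3)c2)c(O)cc1OCc1ccccc1)c1ccc(OCc2ccccc2)cc1
F2 | step 10 | lower-unit (2S,3R) diastereomer of 16 | O(Cc5ccccc5)c1ccc([C@H]2Oc3cc(OCc5ccccc5)ccc3[C@@H](c3cc4c(cc3OCc5ccccc5)O[C@@H](c3ccc(OCc5ccccc5)c(OCc5ccccc5)c3)[C@H](O)C4)[C@@H]2O)cc1
F3 | step 7 | {[4-(benzyloxy)-2-bromo-5-iodophenyl]methoxy}(tert-butyl)dimethylsilane | CC(C)(C)[Si](C)(C)OCc1cc(I)c(OCc2ccccc2)cc1Br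
F4 | step 7 | [2-(benzyloxy)-4-bromo-5-({[tert-butyl(dimethyl)silyl]oxy}methyl)phenyl]magnesium chloride | Cl[Mg]c1cc(CO[Si](C)(C)C(C)(C)C)c(Br)cc1OCc1ccccc1
F5 | step 7 | racemic 3-[4-(benzyloxy)-2-bromophenyl]-3-[2-(benzyloxy)-4-bromo-5-({[tert-butyl(dimethyl)silyl]oxy}methyl)phenyl]-1-[4-(benzyloxy)phenyl]propan-1-one | O=C(CC(c1ccc(OCc2ccccc2)cc1Br)c1cc(CO[Si](C)(C)C(C)(C)C)c(Br)cc1OCc1ccccc1)c1ccc(OCc2ccccc2)cc1
F6 | step 7 | racemic 3-[4-(benzyloxy)-2-bromophenyl]-3-[2-(benzyloxy)-4-bromo-5-(hydroxymethyl)phenyl]-1-[4-(benzyloxy)phenyl]propan-1-one | O=C(CC(c1ccc(OCc2ccccc2)cc1Br)c1cc(CO)c(Br)cc1OCc1ccccc1)c1ccc(OCc2ccccc2)cc1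
F7 | step 7 | (3S)-enantiomer of 9 | O=C(C[C@H](c1ccc(OCc2ccccc2)cc1Br)c1cc(CO)c(Br)cc1OCc1ccccc1)c1ccc(OCc2ccccc2)cc1
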